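**Plan**
1. Retrosynthetic cuts, in order: the two O–CH3 bonds of a 5,7-dimethyl ether; the C16′–C17′ bond of the side chain (C1′ is the carbon on chromone C2); then O1–C2 and C2–C3 of the 4-pyranone ring.
2. Enabling feature: the group on C2 of the 4H-chromen-4-one is an unbranched, heteroatom-free C31 polymethylene chain. C16′ and C17′ are therefore plain CH2 carbons, and each can arise as a primary radical from a carboxylic acid by loss of CO2. C17′–C31′ is palmitic acid minus CO2, and C2 plus C1′–C16′ is octadecanedioic acid minus one CO2.
3. Forward: the benzene ring is bought complete as C-methylphloracetophenone. Selective 4,6-di-O-methylation leaves free the OH next to the C-methyl group; this OH becomes O1 and fixes the 8-methyl pattern. The pyranone ring then arises by Baker–Venkataraman shift and cyclodehydration with mono-tert-butyl octadecanedioate.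
4. Both acids are activated as N-hydroxyphthalimide esters and joined by a nickel-electrocatalytic doubly decarboxylative coupling. It is run reductively, so the oxidisable dialkoxyarene never meets a Kolbe anode. BBr3 removes the two methyl groups last.
5. Stereochemistry: the target has no stereocentre and no stereogenic double bond, so nothing has to be set.

Key step: step 6

Remark on the chemistry: the target is achiral, so the question of a single enantiomer does not arise. Compounds 1, 3 and 8 are taken as catalogue chemicals.

**Step 1**
Reactants: 1 2,4,6-trihydroxy-3-methylacetophenone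
Product: 2 2-hydroxy-4,6-dimethoxy-3-methylacetophenone
Conditions: Me2SO4 (2.05 equiv), K2CO3 (2.2 equiv), acetone, reflux
Reagents that add atoms: dimethyl sulfate, COS(=O)(=O)OC
Why: Williamson-type O-methylation, in which the acidic 4-OH and the less hindered 6-OH should react while the 2-OH stays free because the 3-methyl group buttresses it into a strong hydrogen bond with the acetyl C=O, which decides the later 8-methyl (not 6-methyl) constitution.

**Step 2**
Reactants: 2 2-hydroxy-4,6-dimethoxy-3-methylacetophenone; 3 18-(tert-butoxy)-18-oxooctadecanoic acid
Product: 4 2-acetyl-3,5-dimethoxy-6-methylphenyl tert-butyl octadecanedioate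
Conditions: DCC (1.2 equiv), DMAP (0.3 equiv), CH2Cl2, 0 °C → rt
Reagents that add atoms: none
Why: Steglich esterification, in which the acylpyridinium species should acylate the hindered, chelated phenol under neutral conditions that leave the tert-butyl ester untouched.

**Step 3**
Reactants: 4 2-acetyl-3,5-dimethoxy-6-methylphenyl tert-butyl octadecanedioate
Product: 6 17-(5,7-dimethoxy-8-methyl-4-oxo-4H-chromen-2-yl)heptadecanoic acid, via beta-diketone ester 5 (not isolated)
Conditions: LiHMDS (3 equiv), THF, −78 °C → rt; sat. aq NH4Cl; crude 5 in TFA/CH2Cl2 (1:1), rt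
Reagents that add atoms: none
Why: Baker–Venkataraman O→C acyl shift (the methyl ketone enolate attacks the neighbouring aryl ester through a six-membered transition state), followed by acid cyclodehydration of the 2-hydroxyaryl 1,3-diketone, with TFA also cleaving the tert-butyl ester to the acid and only one free phenol OH present so that only the 8-methylchromone can form.

**Step 4**
Reactants: 6 17-(5,7-dimethoxy-8-methyl-4-oxo-4H-chromen-2-yl)heptadecanoic acid
Product: 7 1,3-dioxoisoindolin-2-yl 17-(5,7-dimethoxy-8-methyl-4-oxo-4H-chromen-2-yl)heptadecanoate
Conditions: N-hydroxyphthalimide (1.1 equiv), DIC (1.1 equiv), DMAP (0.1 equiv), CH2Cl2, rt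
Reagents that add atoms: N-hydroxyphthalimide, O=C1c2ccccc2C(=O)N1O
Why: Carbodiimide esterification installs the redox-active ester as the activating group for decarboxylation, and the chromone and aryl methyl ethers are inert to it.

**Step 5**
Reactants: 8 palmitic acid (hexadecanoic acid)
Product: 9 1,3-dioxoisoindolin-2-yl hexadecanoate
Conditions: N-hydroxyphthalimide (1.1 equiv), DIC (1.1 equiv), DMAP (0.1 equiv), CH2Cl2, rt
Reagents that add atoms: N-hydroxyphthalimide, O=C1c2ccccc2C(=O)N1O
Why: The same carbodiimide esterification turns the cheap C16 fatty acid into a crystalline redox-active ester that can be dosed exactly.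

**Step 6**
Reactants: 7 1,3-dioxoisoindolin-2-yl 17-(5,7-dimethoxy-8-methyl-4-oxo-4H-chromen-2-yl)heptadecanoate; 9 1,3-dioxoisoindolin-2-yl hexadecanoate (3 equiv)
Product: 10 2-hentriacontyl-5,7-dimethoxy-8-methyl-4H-chromen-4-one
Conditions: NiCl2·6H2O (20 mol %), 4,4′,4″-tri-tert-butyl-2,2′:6′,2″-terpyridine (20 mol %), NaI, DMF/THF (2:1), Zn(+)/RVC(−), undivided cell, constant current, 35 °C; 1 M HCl work-up
Reagents that add atoms: none
Why: Cathodically formed low-valent (terpyridine)nickel transfers one electron to each phthalimide ester, whose radical anion breaks its N–O bond and loses CO2, so that 7 gives the primary 16-(chromon-2-yl)hexadecyl radical and 9 the primary pentadecyl radical; capture of both at nickel gives a dialkylnickel(III) species that forms the CH2–CH2 bond by reductive elimination, with the dissolving zinc anode supplying the two electrons. The closest known reaction type is the nickel-electrocatalytic doubly decarboxylative C(sp3)–C(sp3) cross-coupling of two redox-active esters, known for primary/primary pairs and the reductive counterpart of a mixed Kolbe electrolysis. No ring is closed and no stereocentre is formed. The selectivity needed is hetero- over homocoupling, which is close to statistical for two primary radicals, so the cheap ester 9 is used in threefold excess, and the polar chromone head group should make triacontane, 10 and the bis-chromone dimer easy to separate on silica. Chemoselectivity rests on the polarity of the cell: the esters and the catalyst are reduced more easily than the 4-pyranone carbonyl, the oxidisable 5,7-dimethoxy-8-methyl ring sees only a zinc anode that dissolves at low potential, and the methyl ethers remove the acidic O–H groups that could protonate alkylnickel intermediates.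

**Step 7**
Reactants: 10 2-hentriacontyl-5,7-dimethoxy-8-methyl-4H-chromen-4-one
Product: 11 2-hentriacontyl-5,7-dihydroxy-8-methyl-4H-chromen-4-one (target)
Conditions: BBr3 (6 equiv), CH2Cl2, −78 °C → rt (40 °C if needed); ice-water quench
Reagents that add atoms: none
Why: Lewis-acid aryl methyl ether cleavage with BBr3, in which the 5-OMe should go first through chelation to the C4 carbonyl and the 7-OMe follows with excess reagent, while the anhydrous medium avoids the pyranone opening and reclosure (Wessely–Moser type) that hot aqueous HI could cause, so the methyl group stays at C8.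

**Compound list**
1 | 2,4,6-trihydroxy-3-methylacetophenone | CC(=O)c1c(O)cc(O)c(C)c1O | starting material
2 | 2-hydroxy-4,6-dimethoxy-3-methylacetophenone | CC(=O)c1c(OC)cc(OC)c(C)c1O | intermediate
3 | 18-(tert-butoxy)-18-oxooctadecanoic acid (mono-tert-butyl octadecanedioate) | OC(=O)CCCCCCCCCCCCCCCCC(=O)OC(C)(C)C | starting material
4 | 2-acetyl-3,5-dimethoxy-6-methylphenyl tert-butyl octadecanedioate | CC(=O)c1c(OC)cc(OC)c(C)c1OC(=O)CCCCCCCCCCCCCCCCC(=O)OC(C)(C)C | intermediate
5 | tert-butyl 20-(2-hydroxy-4,6-dimethoxy-3-methylphenyl)-18,20-dioxoicosanoate | CC(C)(C)OC(=O)CCCCCCCCCCCCCCCCC(=O)CC(=O)c1c(OC)cc(OC)c(C)c1O | intermediate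
6 | 17-(5,7-dimethoxy-8-methyl-4-oxo-4H-chromen-2-yl)heptadecanoic acid | OC(=O)CCCCCCCCCCCCCCCCc1cc(=O)c2c(OC)cc(OC)c(C)c2o1 | intermediate
7 | 1,3-dioxoisoindolin-2-yl 17-(5,7-dimethoxy-8-methyl-4-oxo-4H-chromen-2-yl)heptadecanoate | O=C(CCCCCCCCCCCCCCCCc1cc(=O)c2c(OC)cc(OC)c(C)c2o1)ON1C(=O)c2ccccc2C1=O | intermediate
8 | palmitic acid (hexadecanoic acid) | CCCCCCCCCCCCCCCC(=O)O | starting material
9 | 1,3-dioxoisoindolin-2-yl hexadecanoate | CCCCCCCCCCCCCCCC(=O)ON1C(=O)c2ccccc2C1=O | intermediate
10 | 2-hentriacontyl-5,7-dimethoxy-8-methyl-4H-chromen-4-one | CCCCCCCCCCCCCCCCCCCCCCCCCCCCCCCc1cc(=O)c2c(OC)cc(OC)c(C)c2o1 | intermediate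
11 | 2-hentriacontyl-5,7-dihydroxy-8-methyl-4H-chromen-4-one (CNP0154031.0) | CCCCCCCCCCCCCCCCCCCCCCCCCCCCCCCc1cc(=O)c2c(O)cc(O)c(C)c2o1 | target

**Step count**
Total step count: 7.
Longest linear sequence: 6 (steps 1, 2, 3, 4, 6, 7).

**Steps most likely to fail**

Step 6. Homocoupling, or hydrogen abstraction and disproportionation of the primary radicals, may outrun cross-capture at nickel. Poor solubility of the waxy esters and fouling of the cathode would make this worse. The fallback replaces the radical/radical pairing by a nucleophile/electrophile pairing, in which cross-selectivity is built in.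
- It sets out from 7.
- Purchased 1-bromopentadecane (CCCCCCCCCCCCCCCBr) and Mg in THF give pentadecylmagnesium bromide F1.
- ZnCl2 (0.5 equiv) converts F1 into dipentadecylzinc F2.
- F2 is coupled with 7 in a nickel-catalysed decarboxylative alkyl–alkyl Negishi reaction (NiCl2·glyme, 4,4′-di-tert-butyl-2,2′-bipyridine, THF/DMF, rt).
- The route is rejoined at 10.

Step 3. The base may expel the phenoxide from the enolisable aryl alkanoate (ketene pathway), or it may trigger intermolecular Claisen condensation in place of the intramolecular acyl shift. The fallback forms the C2–C3 bond intermolecularly and never exposes an aryl alkanoate to base.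
- It sets out from 2 and 3.
- Acid 3 and carbonyldiimidazole in THF give tert-butyl 18-(1H-imidazol-1-yl)-18-oxooctadecanoate F3.
- Ketone 2 is deprotonated twice in situ with LiHMDS (3.3 equiv, THF, −78 °C) and C-acylated with F3.
- The route is rejoined at 5, which is cyclised with TFA as before to 6.

Step 1. Site selection between the two ortho-hydroxy groups may be poor, and over-methylation or C-methylation of the phloroglucinol ring may occur. The fallback moves the selection from alkylation to dealkylation.
- It sets out from 1.
- Exhaustive methylation (excess Me2SO4, K2CO3, acetone, reflux) gives 2,4,6-trimethoxy-3-methylacetophenone F4.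
- BCl3 (1.1 equiv, CH2Cl2, −78 → 0 °C) then cleaves one methoxy group ortho to the carbonyl under chelation control. The one flanked by acetyl and methyl is twisted out of conjugation and is the most basic and most strained, so it should be the one removed.
- The route is rejoined at 2.

**Further compounds**
F1 | step 6 | pentadecylmagnesium bromide | CCCCCCCCCCCCCCC[Mg]Br
F2 | step 6 | dipentadecylzinc | CCCCCCCCCCCCCCC[Zn]CCCCCCCCCCCCCCC
F3 | step 3 | tert-butyl 18-(1H-imidazol-1-yl)-18-oxooctadecanoate | CC(C)(C)OC(=O)CCCCCCCCCCCCCCCCC(=O)n1ccnc1
F4 | step 1 | 2,4,6-trimethoxy-3-methylacetophenone | CC(=O)c1c(OC)cc(OC)c(C)c1OC
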